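Readings and results stem from a simulated flask with constants of no real substance, and the scatter is random.

**The vessel.** The vessel is closed, stirred and isothermal. Za meets Zd, a solid with none of it dissolved at the start, and Ze forms.

| flask | Za | Zd | temperature | remark | time |
|---|---|---|---|---|---|
| elm | 0.050 M | 0.025 M | 25 °C | the very flask that is asked about, followed so far |  |
| larch | 0.075 M | 0.025 M | 31 °C | run made earlier |  |
| flask | 0.050 M | 0.0250 M | 25 °C |  | 15 h |

| run | time / min | Ze / % | Za / % |
|---|---|---|---|
| elm | 120 | 50.7 | 8.3 |
| elm | 300 | 50.2 | 0 |
| elm | 600 | 49.1 | 0.4 |
| elm | 900 | 48.0 | 0.7 |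
| larch | 5.00 | 6.2 | 82.5 |
| larch | 10.0 | 12.7 | 65.2 |
| larch | 15.0 | 22.1 | 54.4 |
| larch | 20.0 | 26.8 | 41.2 |

(readings scatter by 1 percentage point)

1. Ze, in percent of the Za first charged, at 15 h
2. the remedy with the largest gain of Ze, or "none" below 2 percentage points (Thursday's / Wednesday's / Tuesday's / Monday's / none)
3. Ze present, with what was taken out counted in, in percent of the Za first charged, after Thursday's
4. Ze present, with what was taken out counted in, in percent of the Za first charged, after Monday's

- Thursday's: change nothing and wait 15 h more
- Wednesday's: at 15 h raise the temperature by 15 K, then wait 15 h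
- Tuesday's: at 15 h take out 90% of the Ze then present, then wait 15 h
- Monday's: at 15 h add Za, 50.0% of the amount charged, then wait 15 h

- given per volume of solution although it is solid: Zd
- Ze that was removed still counts
- the numbers in the tables scatter by 1 percentage point (one standard deviation)
- at the start none of Zd is in solution
- additions bring no volume worth counting

**Main step.** I take the main step first: one Za and one Zd give one Ze. Ze then cannot pass the Zd charged as a fraction of the Za charged, 50.0%, which I call the Zd ceiling. In the flask Zd is the limiting reagent.

**Second path.** In the elm run at 120 min, Ze reads 50.7% and Za 8.3%, so these readings leave 41.0% of the charge as neither. A path therefore takes Za without giving Ze. But the Za beyond the ceiling is 50.0%, and the loss is smaller than that, so at that reading of the elm run it fits within the Za that the ceiling leaves over.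

**The rest.** The first Za reading of the elm run gives an average half-life of about 33.4 min, and 15 h is 26.9 of those. In the elm run Ze reads 2.7 percentage points lower at 900 min than at 120 min, each reading scattering by 1 point, and I choose to carry no decay. My reckoning is therefore 50.0% now and after Thursday's. Monday's adds Za but no Zd, so I reckon 50.0% of the first charge there too, and I expect no remedy to gain 2 points.

**The forecast.** The forecast gives 48% now (46.8% to 49.2%), 45% after Thursday's, 45.2% after Monday's, and none as the best remedy: “Ze looks capped by Zd”. It differs from my reckoning by adding a slow decay of Ze.

**The result.** The flask gives 50.0% at 15 h, 50.0% after Thursday's and 50.0% after Monday's, and the best remedy is none.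

    Za + Zb → Ze (k = 8.40 /M/min, Ea = 53.0 kJ/mol)
    Za → Zc (k = 0.0120 /min, Ea = 81.0 kJ/mol)
    Zd ⇌ Zb, rate k3*(cs3 - [Zb]) while solid is left; crystals form when [Zb] > cs3 (solubility = 14.0 mM, k = 0.0930 /min)
    (constants at 25 °C)

**The comparison.** In the flask, half of the dissolving of Zd is done by 11.5 min, sooner than the 58 min half-life of Za by its loss to Zc alone. At 900 min the flask holds Ze at 50.0%, level with the ceiling, with Zc at 50.0% and Zd at 0% of its own charge. The same flask with 0.043 M of Zd has a ceiling of 86.0% and gives 72.6%, below that ceiling, with 16% of its Zd left.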